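**Atom labels (one-line convention):** germacrane numbering is used throughout – ring C1–C10, lactone O on C6, C7 carries C11(=C13H2)–C12(=O), C8 carries the 3-methylbutanoate, C14 is the formyl carbon on C10, C15 the hydroxymethyl carbon on C4. The target is (6R,7S,8R), with both ring alkenes E by the sequence rules (C3 cis to C6, C9 cis to C2).

## Retrosynthetic overview

1. Last step: the ten-membered ring is closed at C8–C9 by adding a C8 α-(acyloxy)alkyl radical to the CH2 end of a 2-(1-methoxyalkyl)acrolein; loss of methanol then gives the C1=C10 enal. The lactone ring is made first, the carbocycle last.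
2. The open-chain precursor comes from a B-alkyl Suzuki coupling at C3–C4 between a (Z)-vinyl iodide lactone and a C1–C3/C9/C10/C14 diene acetal (acrolein plus a 2-lithioacrolein acetal).
3. The cis lactone (C6, C7) comes from a catalytic asymmetric 2-(methoxycarbonyl)allylation of a (Z)-β-iodo enal (from but-2-yne-1,4-diol) with a Baylis–Hillman-derived bromide (methyl acrylate plus glyoxal mono-acetal).
4. The C8 acetal is turned into the radical precursor by aldehyde/acyl chloride addition, which also installs the 3-methylbutanoate.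

## Route

Step 1
Reactants: 1 but-2-yne-1,4-diol
Product: 2 4-[(tert-butyldiphenylsilyl)oxy]but-2-yn-1-ol
Conditions: TBDPSCl (1 equiv), imidazole, 1 (4 equiv), DMF, 0 °C → rt
Reagents that add atoms: tert-butyl(chloro)diphenylsilane, CC(C)(C)[Si](Cl)(c1ccccc1)c1ccccc1
Why: statistical monosilylation of a symmetrical diol used in excess (silyl ether formation); no stereocentre is involved.

Step 2
Reactants: 2 4-[(tert-butyldiphenylsilyl)oxy]but-2-yn-1-ol
Product: 4 (Z)-4-[(tert-butyldiphenylsilyl)oxy]-3-iodobut-2-en-1-ol, via cyclic vinylalanate 3 (not isolated)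
Conditions: NaAlH2(OCH2CH2OCH3)2, THF, 0 °C → rt; then I2, −78 → 0 °C
Reagents that add atoms: iodine, II
Why: hydroxyl-directed trans-hydroalumination of the propargylic alcohol puts hydride on C5 and aluminium on C4 through a five-membered alkoxyaluminate, and iodinolysis with retention gives the (Z)-iodoalkene in which iodine (later C3) is cis to C6.

Step 3
Reactants: 4 (Z)-4-[(tert-butyldiphenylsilyl)oxy]-3-iodobut-2-en-1-ol
Product: 5 (Z)-4-[(tert-butyldiphenylsilyl)oxy]-3-iodobut-2-enal
Conditions: MnO2 (15 equiv), CH2Cl2, rt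
Reagents that add atoms: none
Why: MnO2 oxidation of a primary allylic alcohol gives the enal without touching the vinyl iodide or the alkene geometry.

Step 4
Reactants: 6 2,2-dimethoxyacetaldehyde; 7 methyl acrylate
Product: 8 methyl 3-hydroxy-4,4-dimethoxy-2-methylidenebutanoate (racemic)
Conditions: DABCO (0.5 equiv), 1,4-dioxane/H2O, rt
Reagents that add atoms: none
Why: Morita–Baylis–Hillman reaction of a reactive, non-enolisable aldehyde with an acrylate; the carbinol centre is erased in step 5.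

Step 5
Reactants: 8 methyl 3-hydroxy-4,4-dimethoxy-2-methylidenebutanoate
Product: 9 methyl (Z)-2-(bromomethyl)-4,4-dimethoxybut-2-enoate
Conditions: NBS, Me2S, CH2Cl2, 0 °C → rt
Reagents that add atoms: N-bromosuccinimide, O=C1CCC(=O)N1Br
Why: Corey–Kim-type activation of the Baylis–Hillman alcohol with SN2' delivery of bromide gives the thermodynamically preferred (Z)-2-(bromomethyl)enoate under neutral conditions that spare the acetal.

Step 6
Reactants: 5 (Z)-4-[(tert-butyldiphenylsilyl)oxy]-3-iodobut-2-enal; 9 methyl (Z)-2-(bromomethyl)-4,4-dimethoxybut-2-enoate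
Product: 11 (4R,5S)-5-[(Z)-3-[(tert-butyldiphenylsilyl)oxy]-2-iodoprop-1-en-1-yl]-4-(dimethoxymethyl)-3-methylideneoxolan-2-one, via silyl ether 10 (not isolated)
Conditions: CrCl2 (10 mol%, nickel-free), 3,6-di-tert-butyl-1,8-bis(4-isopropyl-4,5-dihydrooxazol-2-yl)carbazole ligand (12 mol%, the enantiomer that gives Si-face addition), Mn, Me3SiCl, THF, rt; then TsOH·H2O, CH2Cl2, rt
Reagents that add atoms: none
Why: catalytic asymmetric Nozaki–Hiyama-type 2-(alkoxycarbonyl)allylation in which the (Z)-allylchromium reacts through a closed six-membered transition state to give the syn adduct (hence the cis β,γ-lactone after acid lactonisation), while the chiral CrCl2–bis(oxazoline) complex directs attack to the Si face of the aldehyde, setting C6 and C7 as in the target.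

Step 7
Reactants: 11 (4R,5S)-5-[(Z)-3-[(tert-butyldiphenylsilyl)oxy]-2-iodoprop-1-en-1-yl]-4-(dimethoxymethyl)-3-methylideneoxolan-2-one
Product: 12 (2S,3R)-2-[(Z)-3-[(tert-butyldiphenylsilyl)oxy]-2-iodoprop-1-en-1-yl]-4-methylidene-5-oxooxolane-3-carbaldehyde
Conditions: CF3CO2H/H2O (9:1), CH2Cl2, 0 °C; used at once
Reagents that add atoms: water, O
Why: acid hydrolysis of the dimethyl acetal under conditions that the silyl ether, vinyl iodide and lactone survive; C7 is not epimerised in cold acid if the aldehyde is carried on directly.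

Step 8
Reactants: 12 (2S,3R)-2-[(Z)-3-[(tert-butyldiphenylsilyl)oxy]-2-iodoprop-1-en-1-yl]-4-methylidene-5-oxooxolane-3-carbaldehyde; 13 3-methylbutanoyl chloride
Product: 15 [(2S,3R)-2-[(Z)-3-[(tert-butyldiphenylsilyl)oxy]-2-iodoprop-1-en-1-yl]-4-methylidene-5-oxooxolan-3-yl](phenylselanyl)methyl 3-methylbutanoate (both C8 epimers), via chloroalkyl ester 14 (not isolated)
Conditions: 13 (1.0 equiv), ZnCl2 (2 mol%), CH2Cl2, −20 °C; then PhSeSiMe3, −20 → 0 °C
Reagents that add atoms: phenyl trimethylsilyl selenide, C[Si](C)(C)[Se]c1ccccc1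
Why: ZnCl2-catalysed addition of the acyl chloride across the aldehyde C=O gives the α-chloroalkyl ester, whose chloride is displaced by the selenosilane through the acyloxycarbenium ion, so O8 receives its ester and C8 becomes a latent radical centre whose configuration does not matter here.

Step 9
Reactants: 16 2-bromo-3,3-dimethoxyprop-1-ene; 17 acrolein
Product: 20 2-(dimethoxymethyl)-3-methoxypenta-1,4-diene (racemic), via vinyllithium 18 (not isolated), via lithium alkoxide 19 (not isolated)
Conditions: t-BuLi (2 equiv), Et2O, −78 °C; 17, −78 °C; then MeI, DMPU, −78 °C → rt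
Reagents that add atoms: iodomethane, CI
Why: bromine–lithium exchange, 1,2-addition of the vinyllithium to acrolein and O-methylation in one pot give a Baylis–Hillman-type ether of acrolein whose carbinol centre is erased in step 12.

Step 10
Reactants: 15 [(2S,3R)-2-[(Z)-3-[(tert-butyldiphenylsilyl)oxy]-2-iodoprop-1-en-1-yl]-4-methylidene-5-oxooxolan-3-yl](phenylselanyl)methyl 3-methylbutanoate; 20 2-(dimethoxymethyl)-3-methoxypenta-1,4-diene
Product: 22 [(2R,3R)-2-[(E)-2-[[(tert-butyldiphenylsilyl)oxy]methyl]-6-(dimethoxymethyl)-5-methoxyhepta-1,6-dien-1-yl]-4-methylidene-5-oxooxolan-3-yl](phenylselanyl)methyl 3-methylbutanoate, via alkylborane 21 (not isolated)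
Conditions: 20 (1.5 equiv), 9-BBN-H, THF, 0 °C → rt; then 15, PdCl2(dppf) (5 mol%), AsPh3, K3PO4 (aq), DMF, rt
Reagents that add atoms: none
Why: 9-BBN-H should hydroborate the monosubstituted vinyl group in preference to the hindered, oxygen-flanked 1,1-disubstituted alkene, and the B-alkyl Suzuki–Miyaura coupling replaces iodine with retention, fixing C3 cis to C6.

Step 11
Reactants: 22 [(2R,3R)-2-[(E)-2-[[(tert-butyldiphenylsilyl)oxy]methyl]-6-(dimethoxymethyl)-5-methoxyhepta-1,6-dien-1-yl]-4-methylidene-5-oxooxolan-3-yl](phenylselanyl)methyl 3-methylbutanoate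
Product: 23 [(2R,3R)-2-[(E)-6-formyl-2-(hydroxymethyl)-5-methoxyhepta-1,6-dien-1-yl]-4-methylidene-5-oxooxolan-3-yl](phenylselanyl)methyl 3-methylbutanoate
Conditions: HF (48% aq.), MeCN, 0 °C → rt
Reagents that add atoms: water, O
Why: aqueous HF cleaves the silyl ether and hydrolyses the allylic dimethyl acetal in one operation, while the α-acyloxy selenide, which ionises poorly, is left intact.

Step 12
Reactants: 23 [(2R,3R)-2-[(E)-6-formyl-2-(hydroxymethyl)-5-methoxyhepta-1,6-dien-1-yl]-4-methylidene-5-oxooxolan-3-yl](phenylselanyl)methyl 3-methylbutanoate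
Product: 25 (3aS,4R,6E,10E,11aR)-6-formyl-10-(hydroxymethyl)-3-methylidene-2-oxo-2,3,3a,4,5,8,9,11a-octahydrocyclodeca[b]furan-4-yl 3-methylbutanoate, via methoxy aldehyde 24 (not isolated)
Conditions: Bu3SnH (1.5 equiv), AIBN (0.2 equiv), syringe pump 8 h, benzene (2 mM), 80 °C; then DBU, rt
Reagents that add atoms: none
Why: Bu3Sn• abstracts PhSe to give the C8 α-acyloxyalkyl radical, which closes the ring by a 10-endo Giese-type macrocyclisation onto the CH2 terminus (C9) of the 2-substituted acrolein; C9 is expected to bond anti to C11 with the ester in the open sector next to H7, which would give the 8R centre (O8 trans to C11), and after hydrogen transfer to C10 DBU eliminates methanol (E1cB) to give the ring-cis (E)-enal.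

## Compound list

1 | but-2-yne-1,4-diol | OCC#CCO | starting material
2 | 4-[(tert-butyldiphenylsilyl)oxy]but-2-yn-1-ol | OCC#CCO[Si](c1ccccc1)(c1ccccc1)C(C)(C)C | intermediate
3 | sodium cyclic alkoxy(alkenyl)bis(2-methoxyethoxy)aluminate from 2 | [Na+].COCCO[Al-]1(OCCOC)OCC=C1CO[Si](c2ccccc2)(c2ccccc2)C(C)(C)C | intermediate (not isolated)
4 | (Z)-4-[(tert-butyldiphenylsilyl)oxy]-3-iodobut-2-en-1-ol | OC/C=C(\I)/CO[Si](c1ccccc1)(c1ccccc1)C(C)(C)C | intermediate
5 | (Z)-4-[(tert-butyldiphenylsilyl)oxy]-3-iodobut-2-enal | O=C/C=C(\I)/CO[Si](c1ccccc1)(c1ccccc1)C(C)(C)C | intermediate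
6 | 2,2-dimethoxyacetaldehyde | COC(OC)C=O | starting material
7 | methyl acrylate | C=CC(=O)OC | starting material
8 | methyl 3-hydroxy-4,4-dimethoxy-2-methylidenebutanoate (racemic) | C=C(C(=O)OC)C(O)C(OC)OC | intermediate
9 | methyl (Z)-2-(bromomethyl)-4,4-dimethoxybut-2-enoate | BrC/C(C(=O)OC)=C\C(OC)OC | intermediate
10 | methyl (Z)-7-[(tert-butyldiphenylsilyl)oxy]-3-(dimethoxymethyl)-6-iodo-2-methylidene-4-[(trimethylsilyl)oxy]hept-5-enoate, syn adduct (C3/C4 as C7/C6 of 11) | C=C(C(=O)OC)[C@@H](C(OC)OC)[C@H](O[Si](C)(C)C)/C=C(\I)/CO[Si](c1ccccc1)(c1ccccc1)C(C)(C)C | intermediate (not isolated)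
11 | (4R,5S)-5-[(Z)-3-[(tert-butyldiphenylsilyl)oxy]-2-iodoprop-1-en-1-yl]-4-(dimethoxymethyl)-3-methylideneoxolan-2-one | C=C1C(=O)O[C@@H]([C@@H]1C(OC)OC)/C=C(\I)/CO[Si](c2ccccc2)(c2ccccc2)C(C)(C)C | intermediate
12 | (2S,3R)-2-[(Z)-3-[(tert-butyldiphenylsilyl)oxy]-2-iodoprop-1-en-1-yl]-4-methylidene-5-oxooxolane-3-carbaldehyde | C=C1C(=O)O[C@@H]([C@@H]1C=O)/C=C(\I)/CO[Si](c2ccccc2)(c2ccccc2)C(C)(C)C | intermediate
13 | 3-methylbutanoyl chloride | CC(C)CC(Cl)=O | starting material
14 | chloro[(2S,3R)-2-[(Z)-3-[(tert-butyldiphenylsilyl)oxy]-2-iodoprop-1-en-1-yl]-4-methylidene-5-oxooxolan-3-yl]methyl 3-methylbutanoate (both C8 epimers) | C=C1C(=O)O[C@@H]([C@@H]1C(Cl)OC(=O)CC(C)C)/C=C(\I)/CO[Si](c2ccccc2)(c2ccccc2)C(C)(C)C | intermediate (not isolated)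
15 | [(2S,3R)-2-[(Z)-3-[(tert-butyldiphenylsilyl)oxy]-2-iodoprop-1-en-1-yl]-4-methylidene-5-oxooxolan-3-yl](phenylselanyl)methyl 3-methylbutanoate (both C8 epimers) | C=C1C(=O)O[C@@H]([C@@H]1C([Se]c2ccccc2)OC(=O)CC(C)C)/C=C(\I)/CO[Si](c2ccccc2)(c2ccccc2)C(C)(C)C | intermediate
16 | 2-bromo-3,3-dimethoxyprop-1-ene | C=C(Br)C(OC)OC | starting material
17 | acrolein (prop-2-enal) | C=CC=O | starting material
18 | [1-(dimethoxymethyl)ethenyl]lithium | [Li]C(=C)C(OC)OC | intermediate (not isolated)
19 | lithium 2-(dimethoxymethyl)penta-1,4-dien-3-olate | [Li+].[O-]C(C=C)C(=C)C(OC)OC | intermediate (not isolated)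
20 | 2-(dimethoxymethyl)-3-methoxypenta-1,4-diene (racemic) | C=CC(OC)C(=C)C(OC)OC | intermediate
21 | 9-[4-(dimethoxymethyl)-3-methoxypent-4-en-1-yl]-9-borabicyclo[3.3.1]nonane | C=C(C(OC)OC)C(OC)CCB1C2CCCC1CCC2 | intermediate (not isolated)
22 | [(2R,3R)-2-[(E)-2-[[(tert-butyldiphenylsilyl)oxy]methyl]-6-(dimethoxymethyl)-5-methoxyhepta-1,6-dien-1-yl]-4-methylidene-5-oxooxolan-3-yl](phenylselanyl)methyl 3-methylbutanoate (epimers at C1 and C8) | C=C1C(=O)O[C@@H]([C@@H]1C([Se]c2ccccc2)OC(=O)CC(C)C)/C=C(/CO[Si](c2ccccc2)(c2ccccc2)C(C)(C)C)CCC(OC)C(=C)C(OC)OC | intermediate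
23 | [(2R,3R)-2-[(E)-6-formyl-2-(hydroxymethyl)-5-methoxyhepta-1,6-dien-1-yl]-4-methylidene-5-oxooxolan-3-yl](phenylselanyl)methyl 3-methylbutanoate (epimers at C1 and C8) | C=C1C(=O)O[C@@H]([C@@H]1C([Se]c2ccccc2)OC(=O)CC(C)C)/C=C(/CO)CCC(OC)C(=C)C=O | intermediate
24 | (3aS,4R,10E,11aR)-6-formyl-10-(hydroxymethyl)-7-methoxy-3-methylidene-2-oxo-2,3,3a,4,5,6,7,8,9,11a-decahydrocyclodeca[b]furan-4-yl 3-methylbutanoate (epimers at C1 and C10) | C=C1C(=O)O[C@@H]2/C=C(/CO)CCC(OC)C(C=O)C[C@@H](OC(=O)CC(C)C)[C@H]12 | intermediate (not isolated)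
25 | (3aS,4R,6E,10E,11aR)-6-formyl-10-(hydroxymethyl)-3-methylidene-2-oxo-2,3,3a,4,5,8,9,11a-octahydrocyclodeca[b]furan-4-yl 3-methylbutanoate | C=C1C(=O)O[C@@H]2/C=C(/CO)CC/C=C(/C=O)C[C@@H](OC(=O)CC(C)C)[C@H]12 | target

## Step count and risks

Total steps: 12. Longest linear sequence: 9 steps (1, 2, 3, 6, 7, 8, 10, 11, 12).

**Step 12 (most likely to fail).** A ten-membered ring is closed by a radical whose simple reduction by Bu3SnH competes, and the C8 configuration rests on a conformational argument. The fallback removes the hydrogen donor and leaves C8 as an alcohol that can be acylated with retention or inversion. It sets out from 12 and comes back to the route at 25. NaBH4 in MeOH/CH2Cl2 at −78 °C reduces the aldehyde to the primary alcohol F1. B-alkyl Suzuki coupling with 21 under the conditions of step 10 gives the acetal alcohol F2. Wet oxalic acid on silica frees only the enal and gives the hydroxy enal F3. Blue-light irradiation with Ir[dF(CF3)ppy]2(dtbbpy)PF6, quinuclidine and Bu4N H2PO4 in MeCN at 2 mM abstracts a hydrogen atom from the CH2OH group; the α-hydroxyalkyl radical closes the ring at C9, and DBU then gives the macrocyclic secondary alcohol F4. Acylation with 13 (pyridine, DMAP), or a Mitsunobu reaction with 3-methylbutanoic acid should F4 be the C8 epimer, gives the silyl ether F5, and aqueous HF gives 25.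

**Step 6.** Enantio- and syn-selectivity of the chromium-catalysed allylation are not established for a γ-substituted bromide carrying an acetal, and 1,4-elimination of methoxide from the allylchromium is possible. The fallback sets out from 9 and comes back at 11. B2pin2 with Pd2(dba)3 (zerovalent palladium) in DMSO converts 9 into the (Z)-allylboronate F6. Allylboration of 5 catalysed by a chiral phosphoric acid (TRIP) through the chair transition state gives the same syn adduct, and TsOH closes it to 11.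

**Step 10.** The hydroboration must discriminate between two terminal alkenes, and the coupling exposes the selenide and the α-methylene lactone to palladium and aqueous base. The fallback sets out from 20 and comes back at 22. Cp2Zr(H)Cl, which adds to the monosubstituted alkene only, followed by I2 gives the primary iodide F7. Zinc dust with LiCl in THF gives the alkylzinc iodide F8, and Negishi coupling with 15 using Pd(PPh3)4 gives 22 without borane or aqueous base.

Further compounds
F1 | step 12 | primary alcohol from 12 (CHO reduced to CH2OH): (4S,5S)-5-[(Z)-3-[(tert-butyldiphenylsilyl)oxy]-2-iodoprop-1-en-1-yl]-4-(hydroxymethyl)-3-methylideneoxolan-2-one | C=C1C(=O)O[C@@H]([C@@H]1CO)/C=C(\I)/CO[Si](c2ccccc2)(c2ccccc2)C(C)(C)C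
F2 | step 12 | Suzuki product of F1 with 21 (analogue of 22 with CH2OH at C8) | C=C1C(=O)O[C@@H]([C@@H]1CO)/C=C(/CO[Si](c2ccccc2)(c2ccccc2)C(C)(C)C)CCC(OC)C(=C)C(OC)OC
F3 | step 12 | hydroxy enal from F2 (acetal hydrolysed, silyl ether kept) | C=C1C(=O)O[C@@H]([C@@H]1CO)/C=C(/CO[Si](c2ccccc2)(c2ccccc2)C(C)(C)C)CCC(OC)C(=C)C=O
F4 | step 12 | 8-hydroxy macrocycle, O15 silyl ether of the 8-deacyl target (8R) | C=C1C(=O)O[C@@H]2/C=C(/CO[Si](c3ccccc3)(c3ccccc3)C(C)(C)C)CC/C=C(/C=O)C[C@@H](O)[C@H]12
F5 | step 12 | O15 tert-butyldiphenylsilyl ether of 25 | C=C1C(=O)O[C@@H]2/C=C(/CO[Si](c3ccccc3)(c3ccccc3)C(C)(C)C)CC/C=C(/C=O)C[C@@H](OC(=O)CC(C)C)[C@H]12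
F6 | step 6 | methyl (E)-4,4-dimethoxy-2-[(4,4,5,5-tetramethyl-1,3,2-dioxaborolan-2-yl)methyl]but-2-enoate | CC1(C)OB(C/C(C(=O)OC)=C\C(OC)OC)OC1(C)C
F7 | step 10 | 2-(dimethoxymethyl)-5-iodo-3-methoxypent-1-ene | C=C(C(OC)OC)C(OC)CCI
F8 | step 10 | [4-(dimethoxymethyl)-3-methoxypent-4-en-1-yl]zinc iodide | C=C(C(OC)OC)C(OC)CC[Zn]I
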